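**Plan**
- Cuts, in retrosynthetic order: O1–C2 of ring C (made last among the ring bonds, by Mitsunobu closure), C3–C4 (dithiane anion plus epoxide), C4–C4a (formylation ortho to the free phenol), N–CH3, then N–C6′ and C2′–C3′ of the piperidine, back to 2,4,6-trihydroxybenzaldehyde.
- Enabling feature: in ring A the piperidine-bearing C6 is para to C8a–O1 and lies between the equivalent oxygens O5 and O7. A 4-substituted 3,5-bis(benzyloxy)phenol therefore has one free hydroxyl and one kind of ortho carbon, so C4a–C4 formation and O1–C2 closure involve no regiochemical choice.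
- The 1,3-relation of O1–C2 to C4=O lets C4 be carried as a 1,3-dithiane. This temporary ring is the acyl anion for the C3–C4 bond and blocks β-elimination during the closure.
- Forward order: piperidine ring on the aryl aldehyde carbon, N-methylation and unmasking of O1, C4 (CHO, then dithiane), C3/C2 by epoxide opening, ring C by O1–C2 closure, dithiane hydrolysis, debenzylation.
- Stereochemistry: C2′ (R) from the (S)-tert-butanesulfinyl auxiliary; C2 (S) from (S)-2-phenyloxirane, by retention in the opening and inversion in the Mitsunobu closure. Both centres are kept away from base afterwards.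

Key step: step 10

Remark: the SMILES is read as (2S) at C2 of the chromanone and (R) at C2′ of the piperidine, and the target is taken as the free base.

Step 1
Reactants: 1 2,4,6-trihydroxybenzaldehyde
Product: 2 2,6-dihydroxy-4-(methoxymethoxy)benzaldehyde
Conditions: MOMCl (1.0 equiv), i-Pr2NEt, THF, 0 °C
Reagents that add atoms: chloromethyl methyl ether (MOMCl), COCCl
Why: Williamson-type O-alkylation in which the 4-OH, the most acidic hydroxyl and the only one not hydrogen-bonded to the formyl group, should react first with one equivalent of MOMCl, which marks the oxygen that becomes O1.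

Step 2
Reactants: 2 2,6-dihydroxy-4-(methoxymethoxy)benzaldehyde
Product: 3 2,6-bis(benzyloxy)-4-(methoxymethoxy)benzaldehyde
Conditions: BnBr (2.5 equiv), K2CO3, DMF, 60 °C
Reagents that add atoms: benzyl bromide, BrCc1ccccc1
Why: Williamson ether synthesis under forcing conditions benzylates the two chelated ortho hydroxyls (the future O5 and O7), and the MOM acetal is stable to base.

Step 3
Reactants: 3 2,6-bis(benzyloxy)-4-(methoxymethoxy)benzaldehyde; 4 (S)-2-methylpropane-2-sulfinamide
Product: 5 (S,E)-N-[2,6-bis(benzyloxy)-4-(methoxymethoxy)benzylidene]-2-methylpropane-2-sulfinamide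
Conditions: Ti(OEt)4 (2.5 equiv), THF, 65 °C
Reagents that add atoms: none
Why: Ti(OEt)4-mediated condensation of an aldehyde with tert-butanesulfinamide (sulfinimine formation), in which the Lewis acid also takes up the water, as this electron-rich, doubly ortho-substituted aldehyde requires.

Step 4
Reactants: 5 (S,E)-N-[2,6-bis(benzyloxy)-4-(methoxymethoxy)benzylidene]-2-methylpropane-2-sulfinamide
Product: 6 (S)-N-[(1R)-1-[2,6-bis(benzyloxy)-4-(methoxymethoxy)phenyl]-5-chloropentyl]-2-methylpropane-2-sulfinamide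
Conditions: Cl(CH2)4MgBr (from Br(CH2)4Cl and Mg, THF), CH2Cl2, −48 °C → 0 °C
Reagents that add atoms: 4-chlorobutylmagnesium bromide, ClCCCC[Mg]Br
Why: Auxiliary-controlled Grignard 1,2-addition to an N-tert-butanesulfinyl aldimine in a non-coordinating solvent, where a six-membered chair transition state (magnesium on the sulfinyl oxygen, tert-butyl equatorial) should deliver the alkyl group to the Re face of the (S)-sulfinimine and set C2′ as (R); a minor diastereomer is separable here.

Step 5
Reactants: 6 (S)-N-[(1R)-1-[2,6-bis(benzyloxy)-4-(methoxymethoxy)phenyl]-5-chloropentyl]-2-methylpropane-2-sulfinamide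
Product: 7 (2R)-2-[2,6-bis(benzyloxy)-4-(methoxymethoxy)phenyl]-1-[(S)-tert-butylsulfinyl]piperidine
Conditions: NaH, DMF, 0 °C → rt
Reagents that add atoms: none
Why: Intramolecular N-alkylation of the sulfinamide anion by the primary chloride (6-exo-tet) should close the piperidine ring without touching the C2′ stereocentre.

Step 6
Reactants: 7 (2R)-2-[2,6-bis(benzyloxy)-4-(methoxymethoxy)phenyl]-1-[(S)-tert-butylsulfinyl]piperidine
Product: 9 3,5-bis(benzyloxy)-4-[(2R)-1-methylpiperidin-2-yl]phenol, via piperidine hydrochloride 8 (not isolated)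
Conditions: HCl (3 M in MeOH), rt → 40 °C; evaporate; then Et3N, 37% aq. CH2O, NaBH(OAc)3, ClCH2CH2Cl, rt
Reagents that add atoms: formaldehyde, C=O
Why: Acidic methanolysis should cleave the N-sulfinyl group and the MOM acetal in one operation while the benzyl ethers survive, and reductive amination with formaldehyde (borohydride reduction of the iminium ion) then installs N-methyl under conditions too mild for hydroxymethylation of the phenol.

Step 7
Reactants: 9 3,5-bis(benzyloxy)-4-[(2R)-1-methylpiperidin-2-yl]phenol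
Product: 10 2,4-bis(benzyloxy)-6-hydroxy-3-[(2R)-1-methylpiperidin-2-yl]benzaldehyde
Conditions: MgCl2, Et3N, (CH2O)n, MeCN, reflux
Reagents that add atoms: formaldehyde (from paraformaldehyde), C=O
Why: Magnesium-mediated ortho-formylation of a phenol (Casnati–Skattebøl reaction), in which the magnesium phenoxide directs formaldehyde ortho to the only free hydroxyl; the two ortho positions are equivalent, so the C4 carbon enters next to the future O1 without a regiochemical choice.

Step 8
Reactants: 10 2,4-bis(benzyloxy)-6-hydroxy-3-[(2R)-1-methylpiperidin-2-yl]benzaldehyde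
Product: 11 3,5-bis(benzyloxy)-2-(1,3-dithian-2-yl)-4-[(2R)-1-methylpiperidin-2-yl]phenol
Conditions: HS(CH2)3SH, BF3·OEt2 (2.5 equiv), CH2Cl2, 0 °C → rt
Reagents that add atoms: propane-1,3-dithiol, SCCCS
Why: Lewis-acid-promoted dithioacetalisation of the aldehyde gives the 1,3-dithiane that serves as the C4 acyl anion equivalent and as a temporary ring, with the excess BF3·OEt2 covering the basic amine.

Step 9
Reactants: 11 3,5-bis(benzyloxy)-2-(1,3-dithian-2-yl)-4-[(2R)-1-methylpiperidin-2-yl]phenol; 12 (S)-2-phenyloxirane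
Product: 14 3,5-bis(benzyloxy)-2-{2-[(2R)-2-hydroxy-2-phenylethyl]-1,3-dithian-2-yl}-4-[(2R)-1-methylpiperidin-2-yl]phenol, via dilithio dianion 13 (not isolated)
Conditions: n-BuLi (2.3 equiv), THF, −30 → 0 °C; then 12, 0 °C → rt
Reagents that add atoms: none
Why: Corey–Seebach umpolung, in which the 2-lithio-1,3-dithiane (phenol carried as its lithium salt) should open the epoxide by SN2 attack at the unsubstituted carbon, forming C3–C4 with retention at the carbinol carbon, whose descriptor becomes (R) only through the change in CIP priorities.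

Step 10
Reactants: 14 3,5-bis(benzyloxy)-2-{2-[(2R)-2-hydroxy-2-phenylethyl]-1,3-dithian-2-yl}-4-[(2R)-1-methylpiperidin-2-yl]phenol
Product: 15 (2S)-5,7-bis(benzyloxy)-6-[(2R)-1-methylpiperidin-2-yl]-2-phenylspiro[chromane-4,2'-[1,3]dithiane]
Conditions: PPh3, DIAD, THF, 0 °C → rt
Reagents that add atoms: none
Why: Intramolecular Mitsunobu etherification: the PPh3/DIAD betaine is protonated by the phenol and converts the (R)-carbinol into an alkoxyphosphonium ion, which the phenoxide O1 displaces from the rear in an SN2 step that forms O1–C2 and expels Ph3P=O. The closest known reaction type is the Mitsunobu cyclisation of 2-(3-hydroxyalkyl)phenols to 2-substituted chromans, including substrates whose C4 carbonyl is masked as a dithioacetal. Ring C (O1, C2, C3, C4, C4a, C8a) closes in the 6-exo-tet mode. C2 is set as (S) by Walden inversion of the (R)-carbinol, whose configuration comes unchanged from (S)-2-phenyloxirane, so the centre is under chiral-pool control and independent of the remote C2′. The step needs substitution to win over elimination and ionisation: the 1,3-dithiane ring at C4 removes the acidic C3 hydrogens that a β-hydroxy ketone would have (no E1cB dehydration to a chalcone, no later retro-oxa-Michael racemisation), and its geminal substitution favours closure (Thorpe–Ingold effect). The step also needs O1 to be the only nucleophile: O5 and O7 are benzylated and O1 is the single free phenol, para to C6, which fixes the 6-(piperidinyl) constitution.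

Step 11
Reactants: 15 (2S)-5,7-bis(benzyloxy)-6-[(2R)-1-methylpiperidin-2-yl]-2-phenylspiro[chromane-4,2'-[1,3]dithiane]
Product: 16 (2S)-5,7-bis(benzyloxy)-6-[(2R)-1-methylpiperidin-2-yl]-2-phenylchroman-4-one
Conditions: Hg(ClO4)2·3H2O, CaCO3, THF–H2O, 0 °C → rt
Reagents that add atoms: water, O
Why: Mercury-assisted hydrolysis of the 1,3-dithiane (thiophilic activation, then water attack on the thionium ion) should release the C4 ketone under buffered, non-basic conditions, so C2 cannot be lost by retro-oxa-Michael ring opening.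

Step 12
Reactants: 16 (2S)-5,7-bis(benzyloxy)-6-[(2R)-1-methylpiperidin-2-yl]-2-phenylchroman-4-one
Product: 17 (2S)-5,7-dihydroxy-6-[(2R)-1-methylpiperidin-2-yl]-2-phenylchroman-4-one
Conditions: H2 (1 atm), 10% Pd/C, AcOH (2 equiv), EtOAc–MeOH, rt; NaHCO3 work-up
Reagents that add atoms: none
Why: Catalytic hydrogenolysis of the two aryl benzyl ethers over Pd/C with the amine kept protonated, where aryl O-benzyl cleavage should be much faster than cleavage of the cyclic benzylic C2–O1 and C2′–N bonds.

**Compound list**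
1 | 2,4,6-trihydroxybenzaldehyde | O=Cc1c(O)cc(O)cc1O | starting material
2 | 2,6-dihydroxy-4-(methoxymethoxy)benzaldehyde | O=Cc1c(O)cc(OCOC)cc1O | intermediate
3 | 2,6-bis(benzyloxy)-4-(methoxymethoxy)benzaldehyde | O=Cc1c(OCc2ccccc2)cc(OCOC)cc1OCc1ccccc1 | intermediate
4 | (S)-2-methylpropane-2-sulfinamide | CC(C)(C)[S@@](N)=O | starting material
5 | (S,E)-N-[2,6-bis(benzyloxy)-4-(methoxymethoxy)benzylidene]-2-methylpropane-2-sulfinamide | CC(C)(C)[S@](=O)/N=C/c1c(OCc2ccccc2)cc(OCOC)cc1OCc1ccccc1 | intermediate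
6 | (S)-N-[(1R)-1-[2,6-bis(benzyloxy)-4-(methoxymethoxy)phenyl]-5-chloropentyl]-2-methylpropane-2-sulfinamide | CC(C)(C)[S@](=O)N[C@H](CCCCCl)c1c(OCc2ccccc2)cc(OCOC)cc1OCc1ccccc1 | intermediate
7 | (2R)-2-[2,6-bis(benzyloxy)-4-(methoxymethoxy)phenyl]-1-[(S)-tert-butylsulfinyl]piperidine | CC(C)(C)[S@](=O)N1CCCC[C@@H]1c1c(OCc2ccccc2)cc(OCOC)cc1OCc1ccccc1 | intermediate
8 | 3,5-bis(benzyloxy)-4-[(2R)-piperidin-2-yl]phenol hydrochloride | Cl.N1CCCC[C@@H]1c1c(OCc2ccccc2)cc(O)cc1OCc1ccccc1 | intermediate
9 | 3,5-bis(benzyloxy)-4-[(2R)-1-methylpiperidin-2-yl]phenol | CN1CCCC[C@@H]1c1c(OCc2ccccc2)cc(O)cc1OCc1ccccc1 | intermediate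
10 | 2,4-bis(benzyloxy)-6-hydroxy-3-[(2R)-1-methylpiperidin-2-yl]benzaldehyde | CN1CCCC[C@@H]1c1c(OCc2ccccc2)cc(O)c(C=O)c1OCc1ccccc1 | intermediate
11 | 3,5-bis(benzyloxy)-2-(1,3-dithian-2-yl)-4-[(2R)-1-methylpiperidin-2-yl]phenol | CN1CCCC[C@@H]1c1c(OCc2ccccc2)cc(O)c(C2SCCCS2)c1OCc1ccccc1 | intermediate
12 | (S)-2-phenyloxirane | C1O[C@H]1c1ccccc1 | starting material
13 | dilithio dianion of 11 (lithium phenoxide, 2-lithio-1,3-dithiane) | [Li+].[Li+].CN1CCCC[C@@H]1c1c(OCc2ccccc2)cc([O-])c([C-]2SCCCS2)c1OCc1ccccc1 | intermediate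
14 | 3,5-bis(benzyloxy)-2-{2-[(2R)-2-hydroxy-2-phenylethyl]-1,3-dithian-2-yl}-4-[(2R)-1-methylpiperidin-2-yl]phenol | CN1CCCC[C@@H]1c1c(OCc2ccccc2)cc(O)c(C2(C[C@@H](O)c3ccccc3)SCCCS2)c1OCc1ccccc1 | intermediate
15 | (2S)-5,7-bis(benzyloxy)-6-[(2R)-1-methylpiperidin-2-yl]-2-phenylspiro[chromane-4,2'-[1,3]dithiane] | CN1CCCC[C@@H]1c1c(OCc2ccccc2)cc2c(c1OCc1ccccc1)C1(SCCCS1)C[C@@H](c1ccccc1)O2 | intermediate
16 | (2S)-5,7-bis(benzyloxy)-6-[(2R)-1-methylpiperidin-2-yl]-2-phenylchroman-4-one | CN1CCCC[C@@H]1c1c(OCc2ccccc2)cc2c(c1OCc1ccccc1)C(=O)C[C@@H](c1ccccc1)O2 | intermediate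
17 | (2S)-5,7-dihydroxy-6-[(2R)-1-methylpiperidin-2-yl]-2-phenylchroman-4-one | CN1CCCC[C@@H]1c1c(O)cc2c(c1O)C(=O)C[C@@H](c1ccccc1)O2 | target

Total step count: 12. Longest linear sequence: 12 steps (1 → 17); 4 and 12 are bought.

**Steps most likely to fail**

Step 9. What may go wrong: incomplete C-lithiation of the electron-rich dithiane in the presence of the phenoxide, or sluggish opening of the epoxide by the hindered tertiary carbanion. The fallback sets out from 11 and returns at 14. The phenol of 11 is masked with MOMCl and NaH in DMF to give the methoxymethyl ether (2R)-2-[2,6-bis(benzyloxy)-3-(1,3-dithian-2-yl)-4-(methoxymethoxy)phenyl]-1-methylpiperidine F1. Its monoanion (n-BuLi, THF, −30 °C) is no longer deactivated by a phenoxide and is supported by lithium coordination to the acetal oxygens. It should open 12 at the unsubstituted carbon to give the carbinol (1R)-2-{2-[2,4-bis(benzyloxy)-6-(methoxymethoxy)-3-[(2R)-1-methylpiperidin-2-yl]phenyl]-1,3-dithian-2-yl}-1-phenylethan-1-ol F2. HCl in MeOH at room temperature then removes the acetal and returns 14.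

Step 10. What may go wrong: ionisation of the alkoxyphosphonium ion with loss of configurational integrity at C2, elimination to a styrene, or alkylation of the hydrazide in place of the hindered phenol. The fallback sets out from 14 and returns at 16, replacing the SN2 closure by an oxa-Michael closure. Hydrolysis of the dithiane of 14 with Hg(ClO4)2 and CaCO3 in aqueous THF should give the β-hydroxy ketone (3R)-1-{2,4-bis(benzyloxy)-6-hydroxy-3-[(2R)-1-methylpiperidin-2-yl]phenyl}-3-hydroxy-3-phenylpropan-1-one F3. NaOAc in EtOH at reflux should dehydrate it (E1cB) to the chalcone (2E)-1-{2,4-bis(benzyloxy)-6-hydroxy-3-[(2R)-1-methylpiperidin-2-yl]phenyl}-3-phenylprop-2-en-1-one F4, which is not isolated. It closes by reversible addition of O1, still the only free phenol, to give 16 together with its C2 epimer (2R)-5,7-bis(benzyloxy)-6-[(2R)-1-methylpiperidin-2-yl]-2-phenylchroman-4-one F5. Because C2′ is fixed as (R), 16 and F5 are diastereomers and should be separable by chromatography or crystallisation; F5 can be returned to the equilibration.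

Step 4. What may go wrong: erosion or reversal of facial selectivity because the ortho benzyloxy groups offer magnesium a competing chelate, or decay of the chloroalkyl Grignard reagent before addition. The fallback sets out from 3 and returns at 8, replacing auxiliary-controlled C–C formation by catalyst-controlled imine reduction.
- 3 is treated with the same Grignard reagent to give the racemic carbinol 1-[2,6-bis(benzyloxy)-4-(methoxymethoxy)phenyl]-5-chloropentan-1-ol F6.
- MnO2 in CH2Cl2 oxidises it to the ketone 1-[2,6-bis(benzyloxy)-4-(methoxymethoxy)phenyl]-5-chloropentan-1-one F7.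
- NaN3 in DMF gives the azido ketone 5-azido-1-[2,6-bis(benzyloxy)-4-(methoxymethoxy)phenyl]pentan-1-one F8.
- Staudinger/aza-Wittig reaction (PPh3, THF) closes it to the cyclic imine 6-[2,6-bis(benzyloxy)-4-(methoxymethoxy)phenyl]-2,3,4,5-tetrahydropyridine F9.
- Asymmetric transfer hydrogenation with RuCl(p-cymene)(TsDPEN) and HCO2H–Et3N, with the ligand enantiomer chosen for the (R)-amine, should give the piperidine (2R)-2-[2,6-bis(benzyloxy)-4-(methoxymethoxy)phenyl]piperidine F10.
- HCl in MeOH removes the MOM group and returns 8 for the methylation of step 6.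

**Further compounds**
F1 | step 9 | (2R)-2-[2,6-bis(benzyloxy)-3-(1,3-dithian-2-yl)-4-(methoxymethoxy)phenyl]-1-methylpiperidine | CN1CCCC[C@@H]1c1c(OCc2ccccc2)cc(OCOC)c(C2SCCCS2)c1OCc1ccccc1
F2 | step 9 | (1R)-2-{2-[2,4-bis(benzyloxy)-6-(methoxymethoxy)-3-[(2R)-1-methylpiperidin-2-yl]phenyl]-1,3-dithian-2-yl}-1-phenylethan-1-ol | CN1CCCC[C@@H]1c1c(OCc2ccccc2)cc(OCOC)c(C2(C[C@@H](O)c3ccccc3)SCCCS2)c1OCc1ccccc1
F3 | step 10 | (3R)-1-{2,4-bis(benzyloxy)-6-hydroxy-3-[(2R)-1-methylpiperidin-2-yl]phenyl}-3-hydroxy-3-phenylpropan-1-one | CN1CCCC[C@@H]1c1c(OCc2ccccc2)cc(O)c(C(=O)C[C@@H](O)c2ccccc2)c1OCc1ccccc1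
F4 | step 10 | (2E)-1-{2,4-bis(benzyloxy)-6-hydroxy-3-[(2R)-1-methylpiperidin-2-yl]phenyl}-3-phenylprop-2-en-1-one | CN1CCCC[C@@H]1c1c(OCc2ccccc2)cc(O)c(C(=O)/C=C/c2ccccc2)c1OCc1ccccc1
F5 | step 10 | (2R)-5,7-bis(benzyloxy)-6-[(2R)-1-methylpiperidin-2-yl]-2-phenylchroman-4-one | CN1CCCC[C@@H]1c1c(OCc2ccccc2)cc2c(c1OCc1ccccc1)C(=O)C[C@H](c1ccccc1)O2
F6 | step 4 | 1-[2,6-bis(benzyloxy)-4-(methoxymethoxy)phenyl]-5-chloropentan-1-ol (racemic) | OC(CCCCCl)c1c(OCc2ccccc2)cc(OCOC)cc1OCc1ccccc1
F7 | step 4 | 1-[2,6-bis(benzyloxy)-4-(methoxymethoxy)phenyl]-5-chloropentan-1-one | O=C(CCCCCl)c1c(OCc2ccccc2)cc(OCOC)cc1OCc1ccccc1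
F8 | step 4 | 5-azido-1-[2,6-bis(benzyloxy)-4-(methoxymethoxy)phenyl]pentan-1-one | [N-]=[N+]=NCCCCC(=O)c1c(OCc2ccccc2)cc(OCOC)cc1OCc1ccccc1
F9 | step 4 | 6-[2,6-bis(benzyloxy)-4-(methoxymethoxy)phenyl]-2,3,4,5-tetrahydropyridine | C1CCN=C(C1)c1c(OCc2ccccc2)cc(OCOC)cc1OCc1ccccc1
F10 | step 4 | (2R)-2-[2,6-bis(benzyloxy)-4-(methoxymethoxy)phenyl]piperidine | N1CCCC[C@@H]1c1c(OCc2ccccc2)cc(OCOC)cc1OCc1ccccc1
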